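A loading of free catalyst 1.52 times higher gives 1.38 times the target at 15.0 d, and that pair of ratios is what I watch in this run.

the same everywhere: starting material 20 mM; partner 1.05 equiv; second catalyst 3.2 mol%

| flask | protic impurity | free catalyst | remark | time |
|---|---|---|---|---|
| blue | 1 mM | 0.025 mol% | run made earlier |  |
| grey | 1 mM | 0.038 mol% | run made earlier |  |
| flask | 1.00 mM | 0.05 mol% |  | 15 d |

| run | time / d | target / % |
|---|---|---|
| blue | 2.00 | 2.9 |
| blue | 3.00 | 3.8 |
| blue | 5.00 | 4.6 |
| blue | 6.00 | 5.6 |
| blue | 10.0 | 6.2 |
| blue | 15.0 | 6.0 |
| grey | 2.00 | 4.3 |
| grey | 3.00 | 6.3 |
| grey | 5.00 | 7.4 |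
| grey | 6.00 | 6.6 |
| grey | 10.0 | 8.4 |
| grey | 15.0 | 8.3 |

(scatter of a reading: 0.5 percentage points)

- when, up to 15 d, the flask holds most target
- the amount of target, in percent of the starting material charged, at that time



I build the flask up one process at a time. In a picture holding the main step by itself, starting material at [starting material] = 20 mM meets partner on the free catalyst, and target climbs towards the full charge at any loading: the target does not respond to loading, and its exponent is 0. The grey run, though, stops near 8.3%. So I add a second process, a loss of starting material that needs no free catalyst and outruns the main step. If that loss is first order in starting material, target is the main step's share, proportional to loading, with an exponent of 1; I hold this only as the steep end of the range, since the order of the loss cannot be read from these runs. The readings lie between these pictures. I cannot name from them what sets the exponent, so I carry it as read, the loading exponent, the slope of ln(target) against ln(loading), an apparent order in free catalyst: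

n = ln(8.3% / 6.0%) / ln(0.038 mol% / 0.025 mol%) = 0.775

This is a reading, and each target value in it carries a scatter of 0.5 percentage points. Going up from the grey run to 0.05 mol%:

target = 8.3% × (0.05 mol% / 0.038 mol%)^n = 10.3%

The forecast, which is not my reckoning, says 11.2% at 15 d, on the ground that “plateau scales about proportionally with loading”.

The flask gives 9.19% at 8.68 d, under my 10.3%.

    starting material + free catalyst ⇌ free catalyst + open intermediate (K = 0.771, k = 1060 M⁻¹ h⁻¹)
    second catalyst + open intermediate ⇌ catalyst intermediate (K = 8.82 M⁻¹, k = 53.8 M⁻¹ h⁻¹)
    partner + catalyst intermediate → second catalyst + target (k = 693 M⁻¹ h⁻¹)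
    free catalyst + target → free catalyst + over-reaction product (k = 139 M⁻¹ h⁻¹)
    partner + protic impurity → quenched reagent (k = 2.13 M⁻¹ h⁻¹)
    2 starting material → homo dimer (k = 4.61 M⁻¹ h⁻¹)

At 15.0 d, target is made at 0.340 of the rate at which it is used up, each step taken net, and the flask holds 8.43%. Carried down from the blue run to the neighbour with 0.013 mol% of free catalyst, n gives 3.61%, while that flask holds 4.45% at 15.0 d.

Readings and results stem from a simulated flask with constants of no real substance; noise was put on by code.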